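The indole's five-membered ring is cut at N1–C2 and C3–C3a. N1, C7a and C3a then come from an ortho-iodoaniline and C2–C3 from an alkyne, so the 4-methoxy-6-bromo pattern is already fixed in 5-bromo-2-iodo-3-methoxyaniline, in which iodine is flanked by NH2 and OMe. The partner is a trimethylsilyl alkyne that already carries the 2-(N-SEM-pyrrol-2-yl)oxazol-5-yl unit. One palladium-catalysed heteroannulation forms both bonds, closes the ring, puts the oxazole on C3 and leaves a removable silyl group on C2. The palladium-sensitive iodine at oxazole C4 is added afterwards by directed magnesiation.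

Key step: step 9

Abbreviations: SEM = [2-(trimethylsilyl)ethoxy]methyl; TIPS = triisopropylsilyl; TMP = 2,2,6,6-tetramethylpiperidide.

Assumption (remark on the chemistry): 4-bromo-2-methoxy-6-nitroaniline is treated as a purchasable compound.

Design note: the pyrrole nitrogen is alkylated before the acetal is unmasked, because a free pyrrole N–H next to the liberated aldehyde would be expected to close to a pyrrolo[1,2-a]pyrazinone instead of letting the amide oxygen form the oxazole. SEM is chosen because it should tolerate carbonate at 100 °C and amide bases and can leave with fluoride together with the N-silyl group.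

Step 1
Reactants: 1 1H-pyrrole-2-carboxylic acid; 2 aminoacetaldehyde dimethyl acetal
Product: 4 N-(2,2-dimethoxyethyl)-1H-pyrrole-2-carboxamide, via acyl imidazole 3 (not isolated)
Conditions: CDI, THF, rt; then 2, rt
Reagents that add atoms: none
Why: Amide coupling through the acyl imidazole, in which CDI turns the acid into an acylating agent that the primary amine attacks at room temperature while the weakly nucleophilic pyrrole N–H and the acetal stay untouched.

Step 2
Reactants: 4 N-(2,2-dimethoxyethyl)-1H-pyrrole-2-carboxamide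
Product: 6 N-(2,2-dimethoxyethyl)-1-SEM-pyrrole-2-carboxamide, via sodium pyrrolide 5 (not isolated)
Conditions: NaH (1.1 equiv), DMF, 0 °C; SEMCl, 0 °C to rt
Reagents that add atoms: 2-(trimethylsilyl)ethoxymethyl chloride, C[Si](C)(C)CCOCCl
Why: N-alkylation of the pyrrolide (SN2 on the chloromethyl ether), where the N–H of a 2-acylpyrrole is several pK units more acidic than the secondary amide N–H, so one equivalent of NaH should deprotonate only the ring nitrogen.

Step 3
Reactants: 6 N-(2,2-dimethoxyethyl)-1-SEM-pyrrole-2-carboxamide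
Product: 7 N-(2-oxoethyl)-1-SEM-pyrrole-2-carboxamide
Conditions: 1 M aq. HCl, THF, rt
Reagents that add atoms: water, O
Why: Acid-catalysed acetal hydrolysis, since the dimethyl acetal is cleaved by dilute aqueous acid at room temperature, conditions under which the N-SEM aminal ether on the electron-poor acylpyrrole and the amide should be stable, and the aldehyde is taken on without storage.

Step 4
Reactants: 7 N-(2-oxoethyl)-1-SEM-pyrrole-2-carboxamide
Product: 8 2-(1-SEM-pyrrol-2-yl)oxazole
Conditions: PPh3, C2Cl6, Et3N, CH2Cl2, 0 °C to rt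
Reagents that add atoms: none
Why: Robinson–Gabriel cyclodehydration under non-acidic conditions, in which the amide oxygen adds to the aldehyde carbon (5-exo-trig), Ph3PCl2 made from PPh3 and C2Cl6 activates the resulting hydroxyl and Et3N-assisted elimination aromatises to the oxazole, with no acid present to threaten the SEM group.

Step 5
Reactants: 8 2-(1-SEM-pyrrol-2-yl)oxazole
Product: 10 5-iodo-2-(1-SEM-pyrrol-2-yl)oxazole, via 5-lithiooxazole 9 (not isolated)
Conditions: LiN(iPr)2, THF, −78 °C; then inverse addition to I2, THF, −78 °C to rt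
Reagents that add atoms: iodine, II
Why: Deprotonative lithiation followed by iodinolysis, because with C2 substituted the C5–H next to oxygen is the most acidic C–H of the oxazole, a lithium amide (unlike an alkyllithium) should not engage the SEM-directed pyrrole α-position, and 5-lithiooxazoles, in contrast to 2-lithiooxazoles, do not ring-open.

Step 6
Reactants: 10 5-iodo-2-(1-SEM-pyrrol-2-yl)oxazole; 11 ethynyltrimethylsilane
Product: 12 2-(1-SEM-pyrrol-2-yl)-5-[(trimethylsilyl)ethynyl]oxazole
Conditions: PdCl2(PPh3)2 (cat.), CuI (cat.), Et3N, THF, rt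
Reagents that add atoms: none
Why: Sonogashira coupling, in which the electron-poor heteroaryl C–I bond undergoes oxidative addition at room temperature and the copper acetylide transmetalates, the C–SiMe3 bond being stable to amine base.

Step 7
Reactants: 13 4-bromo-2-methoxy-6-nitroaniline
Product: 15 5-bromo-2-iodo-1-methoxy-3-nitrobenzene, via arenediazonium hydrogensulfate 14 (not isolated)
Conditions: NaNO2, H2SO4, AcOH, 0–10 °C; then KI, H2O, 0 °C to rt
Reagents that add atoms: potassium iodide, [K+].[I-]
Why: Sandmeyer-type iododediazoniation, in which the weakly basic nitroaniline is diazotised in H2SO4/AcOH and iodide reduces the diazonium ion to an aryl radical that is captured as the aryl iodide without copper, so iodine takes exactly the position of the amino group between OMe and NO2.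

Step 8
Reactants: 15 5-bromo-2-iodo-1-methoxy-3-nitrobenzene
Product: 16 5-bromo-2-iodo-3-methoxyaniline
Conditions: Fe powder, AcOH, EtOH, 80 °C
Reagents that add atoms: none
Why: Béchamp-type reduction of the nitro group by iron in acetic acid (dissolving-metal electron transfer), which should leave both C–I and C–Br untouched, in contrast to catalytic hydrogenation.

Step 9
Reactants: 16 5-bromo-2-iodo-3-methoxyaniline; 12 2-(1-SEM-pyrrol-2-yl)-5-[(trimethylsilyl)ethynyl]oxazole
Product: 17 6-bromo-4-methoxy-3-[2-(1-SEM-pyrrol-2-yl)oxazol-5-yl]-2-(trimethylsilyl)-1H-indole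
Conditions: Pd(OAc)2 (10 mol %), LiCl (1 equiv), Na2CO3 (3 equiv), DMF, 100 °C
Reagents that add atoms: none
Why: Zerovalent palladium formed from Pd(OAc)2 inserts into the C–I bond of 16 to give an aryl complex of divalent palladium, the alkyne coordinates and undergoes syn-carbopalladation with the aryl group delivered to the oxazole-bearing carbon and palladium to the silyl-bearing carbon, the aniline nitrogen then binds palladium, and C–N reductive elimination from the six-membered azapalladacycle releases the indole and zerovalent palladium. The closest known reaction type is the Larock indole synthesis of 2-iodoanilines with aryl(trialkylsilyl)acetylenes. The five-membered ring (N1, C2, C3, C3a, C7a) closes as a formal [3+2] heteroannulation, C3–C3a being made in the insertion and N1–C2 in the reductive elimination; no stereocentre is created. Two selectivities are needed: the regiochemistry of insertion, secured by the bulky Me3Si group, which avoids the crowded aryl terminus in the insertion and therefore ends on C2 next to nitrogen, and the preference for iodide over bromide, secured by the weaker C–I bond under ligand-free conditions at moderate temperature. Because iodine is flanked by NH2 and OMe in 16, the benzene ring offers no regiochemical choice, so OMe must end on C4 and Br on C6.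

Step 10
Reactants: 17 6-bromo-4-methoxy-3-[2-(1-SEM-pyrrol-2-yl)oxazol-5-yl]-2-(trimethylsilyl)-1H-indole
Product: 18 6-bromo-4-methoxy-3-[2-(1-SEM-pyrrol-2-yl)oxazol-5-yl]-1H-indole
Conditions: 2 M aq. HCl, THF/MeOH, rt
Reagents that add atoms: none
Why: Protodesilylation by electrophilic ipso substitution, in which protonation of the electron-rich 4-methoxyindole at C2 gives a cation stabilised by the β-silicon and loss of the silyl group to water restores the indole, while dilute acid at room temperature should spare the N-SEM group, the oxazole and the aryl bromide.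

Step 11
Reactants: 18 6-bromo-4-methoxy-3-[2-(1-SEM-pyrrol-2-yl)oxazol-5-yl]-1H-indole
Product: 20 6-bromo-4-methoxy-3-[2-(1-SEM-pyrrol-2-yl)oxazol-5-yl]-1-TIPS-indole, via sodium indolide 19 (not isolated)
Conditions: NaH, THF, 0 °C; TIPSCl, 0 °C to rt
Reagents that add atoms: chlorotriisopropylsilane, CC(C)[Si](Cl)(C(C)C)C(C)C
Why: N-silylation of the sodium indolide, where the indole N–H is the only acidic N–H left and the triisopropylsilyl group both removes it and screens C2–H and C7–H against the amide base of the next step.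

Step 12
Reactants: 20 6-bromo-4-methoxy-3-[2-(1-SEM-pyrrol-2-yl)oxazol-5-yl]-1-TIPS-indole
Product: 22 6-bromo-3-[4-iodo-2-(1-SEM-pyrrol-2-yl)oxazol-5-yl]-4-methoxy-1-TIPS-indole, via 4-magnesiated oxazole 21 (not isolated)
Conditions: TMPMgCl·LiCl (1.5 equiv), THF, −20 to 0 °C; then I2, −20 °C to rt
Reagents that add atoms: iodine, II
Why: Directed magnesiation with a hindered magnesium amide followed by iodinolysis, since C4–H is the only C–H of the oxazole and lies next to the coordinating ring nitrogen N3, indole C2–H is shielded by the silyl group on N1, and a magnesium amide does not undergo halogen–metal exchange with the aryl bromide.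

Step 13
Reactants: 22 6-bromo-3-[4-iodo-2-(1-SEM-pyrrol-2-yl)oxazol-5-yl]-4-methoxy-1-TIPS-indole
Product: 24 6-bromo-3-[4-iodo-2-(1H-pyrrol-2-yl)oxazol-5-yl]-4-methoxy-1H-indole, via N-desilylated indole 23 (not isolated)
Conditions: Bu4NF (excess), THF, rt, then 65 °C
Reagents that add atoms: none
Why: Fluoride-induced desilylation, in which the indole N–Si bond is cleaved at room temperature and, on warming, fluoride attacks the SEM silicon so that ethene and formaldehyde are expelled and the oxazole-stabilised pyrrolide leaves, while C–I, C–Br and the methyl ether are inert to fluoride.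

Compound list
1 | 1H-pyrrole-2-carboxylic acid | OC(=O)c1ccc[nH]1 | starting material
2 | aminoacetaldehyde dimethyl acetal (2,2-dimethoxyethanamine) | NCC(OC)OC | starting material
3 | (1H-imidazol-1-yl)(1H-pyrrol-2-yl)methanone | O=C(c1ccc[nH]1)n1ccnc1 | intermediate
4 | N-(2,2-dimethoxyethyl)-1H-pyrrole-2-carboxamide | COC(CNC(=O)c1ccc[nH]1)OC | intermediate
5 | sodium 2-[(2,2-dimethoxyethyl)carbamoyl]pyrrol-1-ide | COC(CNC(=O)c1ccc[n-]1)OC.[Na+] | intermediate
6 | N-(2,2-dimethoxyethyl)-1-{[2-(trimethylsilyl)ethoxy]methyl}pyrrole-2-carboxamide | COC(CNC(=O)c1cccn1COCC[Si](C)(C)C)OC | intermediate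
7 | N-(2-oxoethyl)-1-{[2-(trimethylsilyl)ethoxy]methyl}pyrrole-2-carboxamide | O=CCNC(=O)c1cccn1COCC[Si](C)(C)C | intermediate
8 | 2-(1-{[2-(trimethylsilyl)ethoxy]methyl}pyrrol-2-yl)oxazole | C[Si](C)(C)CCOCn1cccc1-c1ncco1 | intermediate
9 | 5-lithio-2-(1-SEM-pyrrol-2-yl)oxazole | [Li]c1cnc(-c2cccn2COCC[Si](C)(C)C)o1 | intermediate
10 | 5-iodo-2-(1-SEM-pyrrol-2-yl)oxazole | Ic1cnc(-c2cccn2COCC[Si](C)(C)C)o1 | intermediate
11 | ethynyltrimethylsilane | C#C[Si](C)(C)C | starting material
12 | 2-(1-SEM-pyrrol-2-yl)-5-[(trimethylsilyl)ethynyl]oxazole | C[Si](C)(C)C#Cc1cnc(-c2cccn2COCC[Si](C)(C)C)o1 | intermediate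
13 | 4-bromo-2-methoxy-6-nitroaniline | COc1cc(Br)cc([N+](=O)[O-])c1N | starting material
14 | 4-bromo-2-methoxy-6-nitrobenzenediazonium hydrogensulfate | COc1cc(Br)cc([N+](=O)[O-])c1[N+]#N.OS(=O)(=O)[O-] | intermediate
15 | 5-bromo-2-iodo-1-methoxy-3-nitrobenzene | COc1cc(Br)cc([N+](=O)[O-])c1I | intermediate
16 | 5-bromo-2-iodo-3-methoxyaniline | Nc1cc(Br)cc(OC)c1I | intermediate
17 | 6-bromo-4-methoxy-3-[2-(1-SEM-pyrrol-2-yl)oxazol-5-yl]-2-(trimethylsilyl)-1H-indole | COc1cc(Br)cc2[nH]c([Si](C)(C)C)c(-c3cnc(-c4cccn4COCC[Si](C)(C)C)o3)c12 | intermediate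
18 | 6-bromo-4-methoxy-3-[2-(1-SEM-pyrrol-2-yl)oxazol-5-yl]-1H-indole | COc1cc(Br)cc2[nH]cc(-c3cnc(-c4cccn4COCC[Si](C)(C)C)o3)c12 | intermediate
19 | sodium 6-bromo-4-methoxy-3-[2-(1-SEM-pyrrol-2-yl)oxazol-5-yl]indol-1-ide | COc1cc(Br)cc2[n-]cc(-c3cnc(-c4cccn4COCC[Si](C)(C)C)o3)c12.[Na+] | intermediate
20 | 6-bromo-4-methoxy-3-[2-(1-SEM-pyrrol-2-yl)oxazol-5-yl]-1-(triisopropylsilyl)indole | COc1cc(Br)cc2n([Si](C(C)C)(C(C)C)C(C)C)cc(-c3cnc(-c4cccn4COCC[Si](C)(C)C)o3)c12 | intermediate
21 | [5-(6-bromo-4-methoxy-1-TIPS-indol-3-yl)-2-(1-SEM-pyrrol-2-yl)oxazol-4-yl]magnesium chloride·LiCl | COc1cc(Br)cc2n([Si](C(C)C)(C(C)C)C(C)C)cc(-c3oc(-c4cccn4COCC[Si](C)(C)C)nc3[Mg]Cl)c12.[Li+].[Cl-] | intermediate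
22 | 6-bromo-3-[4-iodo-2-(1-SEM-pyrrol-2-yl)oxazol-5-yl]-4-methoxy-1-(triisopropylsilyl)indole | COc1cc(Br)cc2n([Si](C(C)C)(C(C)C)C(C)C)cc(-c3oc(-c4cccn4COCC[Si](C)(C)C)nc3I)c12 | intermediate
23 | 6-bromo-3-[4-iodo-2-(1-SEM-pyrrol-2-yl)oxazol-5-yl]-4-methoxy-1H-indole | COc1cc(Br)cc2[nH]cc(-c3oc(-c4cccn4COCC[Si](C)(C)C)nc3I)c12 | intermediate
24 | 6-bromo-3-[4-iodo-2-(1H-pyrrol-2-yl)oxazol-5-yl]-4-methoxy-1H-indole | COc1cc(Br)cc2[nH]cc(-c3oc(-c4ccc[nH]4)nc3I)c12 | target

Total step count: 13.
Longest linear sequence: 11 steps (steps 1–6 and 9–13, from 1H-pyrrole-2-carboxylic acid); steps 7–8 form the short second branch.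

Steps most likely to fail

Step 9. Oxidative addition may spread from the C–I bond to the C–Br bond, the alkyne may lose its silyl group under hot carbonate before it inserts (which removes the regiocontrol), or the azole nitrogens may sequester palladium and stall turnover. The fallback builds the same ring by aminopalladation of an alkyne already attached to the benzene ring, not by carbopalladation. Setting out from 16, Sonogashira coupling with 11 at the C–I bond (PdCl2(PPh3)2, CuI, Et3N) would give 5-bromo-3-methoxy-2-[(trimethylsilyl)ethynyl]aniline F1. K2CO3 in MeOH would free the terminal alkyne 5-bromo-2-ethynyl-3-methoxyaniline F2, and trifluoroacetic anhydride/pyridine would give N-(5-bromo-2-ethynyl-3-methoxyphenyl)-2,2,2-trifluoroacetamide F3. With Pd(PPh3)4 and Cs2CO3 in MeCN at 60–80 °C without copper, oxidative addition to the oxazolyl iodide 10, anti-aminopalladation of the alkyne by the trifluoroacetamide nitrogen and C–C reductive elimination would close the ring with the oxazole on C3 and hydrogen on C2. This gives 6-bromo-4-methoxy-3-[2-(1-SEM-pyrrol-2-yl)oxazol-5-yl]-1-(trifluoroacetyl)indole F4, whose N-acyl group K2CO3/MeOH removes on work-up. The route is rejoined at 18, so steps 6, 9 and 10 are bypassed.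

Step 12. Deprotonation may stray to a ring position other than oxazole C4 (pyrrole C5 next to the SEM-bearing nitrogen, or indole C5 between methoxy and bromine) or stay incomplete, so that iodine is delivered unselectively. The fallback generates the C4 anion by halogen–magnesium exchange at a bromine placed there from the outset.
- Setting out from 8, lithiation as in step 5 (via 9) and quenching with BrCCl2CCl2Br would give 5-bromo-2-(1-SEM-pyrrol-2-yl)oxazole F5.
- LiN(iPr)2 at −78 °C would trigger the halogen dance to 4-bromo-5-lithio-2-(1-SEM-pyrrol-2-yl)oxazole F6, which I2 would trap as 4-bromo-5-iodo-2-(1-SEM-pyrrol-2-yl)oxazole F7.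
- Sonogashira coupling with 11 at the C–I bond would give 4-bromo-2-(1-SEM-pyrrol-2-yl)-5-[(trimethylsilyl)ethynyl]oxazole F8.
- Heteroannulation with 16 under the conditions of step 9 would give 6-bromo-3-[4-bromo-2-(1-SEM-pyrrol-2-yl)oxazol-5-yl]-4-methoxy-2-(trimethylsilyl)-1H-indole F9, and dilute HCl would give 6-bromo-3-[4-bromo-2-(1-SEM-pyrrol-2-yl)oxazol-5-yl]-4-methoxy-1H-indole F10.
- NaH would give sodium 6-bromo-3-[4-bromo-2-(1-SEM-pyrrol-2-yl)oxazol-5-yl]-4-methoxyindol-1-ide F11, and TIPSCl would give 6-bromo-3-[4-bromo-2-(1-SEM-pyrrol-2-yl)oxazol-5-yl]-4-methoxy-1-(triisopropylsilyl)indole F12.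
- i-PrMgCl·LiCl at −20 °C should exchange the oxazole bromide, which is flanked by the ring nitrogen and far more electron-poor than the bromide on the methoxyindole ring, and so return to 21; I2 then gives 22.

Step 13. Fragmentation of the pyrrole N-SEM group by fluoride may stop short, the liberated formaldehyde may add back to the deprotonated azoles, or prolonged heating may erode the C–I bond. The fallback removes the two nitrogen groups separately and cleaves the SEM group by acid. Setting out from 22, Bu4NF at 0 °C would remove only the N-silyl group and 23 would be isolated. Trifluoroacetic acid in CH2Cl2 at room temperature would then cleave the SEM ether through the N-acyliminium-type cation to 6-bromo-3-{2-[1-(hydroxymethyl)pyrrol-2-yl]-4-iodooxazol-5-yl}-4-methoxy-1H-indole F13. NH3 in MeOH would release formaldehyde from this hemiaminal and give 24.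

Further compounds
F1 | step 9 | 5-bromo-3-methoxy-2-[(trimethylsilyl)ethynyl]aniline | COc1cc(Br)cc(N)c1C#C[Si](C)(C)C
F2 | step 9 | 5-bromo-2-ethynyl-3-methoxyaniline | COc1cc(Br)cc(N)c1C#C
F3 | step 9 | N-(5-bromo-2-ethynyl-3-methoxyphenyl)-2,2,2-trifluoroacetamide | COc1cc(Br)cc(NC(=O)C(F)(F)F)c1C#C
F4 | step 9 | 6-bromo-4-methoxy-3-[2-(1-SEM-pyrrol-2-yl)oxazol-5-yl]-1-(trifluoroacetyl)indole | COc1cc(Br)cc2n(C(=O)C(F)(F)F)cc(-c3cnc(-c4cccn4COCC[Si](C)(C)C)o3)c12
F5 | step 12 | 5-bromo-2-(1-SEM-pyrrol-2-yl)oxazole | Brc1cnc(-c2cccn2COCC[Si](C)(C)C)o1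
F6 | step 12 | 4-bromo-5-lithio-2-(1-SEM-pyrrol-2-yl)oxazole | [Li]c1oc(-c2cccn2COCC[Si](C)(C)C)nc1Br
F7 | step 12 | 4-bromo-5-iodo-2-(1-SEM-pyrrol-2-yl)oxazole | Ic1oc(-c2cccn2COCC[Si](C)(C)C)nc1Br
F8 | step 12 | 4-bromo-2-(1-SEM-pyrrol-2-yl)-5-[(trimethylsilyl)ethynyl]oxazole | C[Si](C)(C)C#Cc1oc(-c2cccn2COCC[Si](C)(C)C)nc1Br
F9 | step 12 | 6-bromo-3-[4-bromo-2-(1-SEM-pyrrol-2-yl)oxazol-5-yl]-4-methoxy-2-(trimethylsilyl)-1H-indole | COc1cc(Br)cc2[nH]c([Si](C)(C)C)c(-c3oc(-c4cccn4COCC[Si](C)(C)C)nc3Br)c12
F10 | step 12 | 6-bromo-3-[4-bromo-2-(1-SEM-pyrrol-2-yl)oxazol-5-yl]-4-methoxy-1H-indole | COc1cc(Br)cc2[nH]cc(-c3oc(-c4cccn4COCC[Si](C)(C)C)nc3Br)c12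
F11 | step 12 | sodium 6-bromo-3-[4-bromo-2-(1-SEM-pyrrol-2-yl)oxazol-5-yl]-4-methoxyindol-1-ide | COc1cc(Br)cc2[n-]cc(-c3oc(-c4cccn4COCC[Si](C)(C)C)nc3Br)c12.[Na+]
F12 | step 12 | 6-bromo-3-[4-bromo-2-(1-SEM-pyrrol-2-yl)oxazol-5-yl]-4-methoxy-1-(triisopropylsilyl)indole | COc1cc(Br)cc2n([Si](C(C)C)(C(C)C)C(C)C)cc(-c3oc(-c4cccn4COCC[Si](C)(C)C)nc3Br)c12
F13 | step 13 | 6-bromo-3-{2-[1-(hydroxymethyl)pyrrol-2-yl]-4-iodooxazol-5-yl}-4-methoxy-1H-indole | COc1cc(Br)cc2[nH]cc(-c3oc(-c4cccn4CO)nc3I)c12
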